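**Retrosynthetic overview**

1. Target ⇒ aryl-alkynyl tetralin diol: the (E)-6,7-alkene is unveiled last by trans-hydroalumination of a propargylic alcohol.
2. ⇒ silyl-capped alkynyl tetralin diol + 4-iodophenol (Sonogashira); the phenol ring is attached after the ring closure.
3. ⇒ linear (3R,4E)-enynol: the tetralin, the only ring formed, is closed by Friedel–Crafts attack of the dimethoxyphenyl ring on C-4 of a 4,5-epoxy-3-ol made in the same flask by matched Sharpless epoxidation. The alkyne stands in for the 6,7-alkene so that C-5 does not ionise.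
4. ⇒ enynone (CBS reduction) ⇒ 4-(3,4-dimethoxyphenyl)butan-2-one + 3-(trimethylsilyl)propynal (aldol condensation).

Assumption: the biosynthetic ring closure is taken to be arene attack on C-4 of the 4,5-epoxide of a linear 1,7-diarylhept-4-en-3-ol; chain positions use heptanoid numbering (C-1 = benzylic CH2 of the dimethoxyphenyl arm, C-7 = carbon bearing the phenol ring).

Note: the side-chain carbinol is labelled S in 8, 10 and 11 and R in 12 with no change in space, because an alkynyl carbon outranks the ring carbon and an alkenyl carbon does not.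

**Route**

Step 1
Reactants: 1 4-(3,4-dimethoxyphenyl)butan-2-one; 2 3-(trimethylsilyl)prop-2-ynal
Product: 5 (E)-1-(3,4-dimethoxyphenyl)-7-(trimethylsilyl)hept-4-en-6-yn-3-one, via aldol adduct 3 (not isolated), via aldol mesylate 4 (not isolated)
Conditions: LDA, THF, −78 °C; 2; then MsCl, Et3N, −78 °C → rt
Reagents that add atoms: none
Why: Kinetic deprotonation of the methyl ketone gives the terminal lithium enolate, which adds to the non-enolisable ynal (directed aldol addition), and mesylation of the aldolate followed by E1cB elimination gives the conjugated (E)-enynone as the thermodynamic isomer (aldol condensation).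

Step 2
Reactants: 5 (E)-1-(3,4-dimethoxyphenyl)-7-(trimethylsilyl)hept-4-en-6-yn-3-one
Product: 6 (3R,4E)-1-(3,4-dimethoxyphenyl)-7-(trimethylsilyl)hept-4-en-6-yn-3-ol
Conditions: (S)-Me-CBS (20 mol%), catecholborane, toluene, −78 °C
Reagents that add atoms: none
Why: Corey–Bakshi–Shibata reduction, in which the (S)-oxazaborolidine binds the ketone with the alkenyl arm as the large group and delivers hydride 1,2 to set C-3 as R (about 90% ee expected), while catecholborane at −78 °C leaves the enyne and the C–Si bond alone.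

Step 3
Reactants: 6 (3R,4E)-1-(3,4-dimethoxyphenyl)-7-(trimethylsilyl)hept-4-en-6-yn-3-ol
Product: 8 (1S,2R)-1-[(1S)-1-hydroxy-3-(trimethylsilyl)prop-2-yn-1-yl]-6,7-dimethoxy-1,2,3,4-tetrahydronaphthalen-2-ol, via epoxy alcohol 7 (not isolated)
Conditions: Ti(OiPr)4 (0.3 equiv), D-(−)-DIPT (0.36 equiv), TBHP (1.2 equiv), 4 Å MS, CH2Cl2, −20 °C; P(OMe)3 (0.3 equiv); then BF3·OEt2 (4 equiv), −78 → −30 °C
Reagents that add atoms: tert-butyl hydroperoxide, CC(C)(C)OO
Why: Proposed new method: the matched Sharpless epoxidation (reagent and substrate control both erythro) puts the (4R,5R)-trans-epoxide on the C4=C5 alkene only and raises the ee because the minor (S)-alcohol is the slow-reacting enantiomer; after surplus TBHP is destroyed with P(OMe)3, BF3 activates the epoxide and the dimethoxyphenyl ring (position para to a methoxy group) opens it at C-4 in a 6-exo, SN2-like Friedel–Crafts alkylation with inversion, C-4 being favoured because an uncomplexed alkynyl group disfavours positive charge at C-5 and 7-endo closure is slower, so C-4 (S) and the retained C-5 carbinol are set and the 1,2-cis tetralin results in one operation; the closest known reactions are Lewis-acid epoxy-arene cyclisations to tetralins and one-flask derivatisation or opening of Sharpless epoxy alcohols after phosphite quench.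

Step 4
Reactants: 8 (1S,2R)-1-[(1S)-1-hydroxy-3-(trimethylsilyl)prop-2-yn-1-yl]-6,7-dimethoxy-1,2,3,4-tetrahydronaphthalen-2-ol; 9 4-iodophenol
Product: 11 (1S,2R)-1-[(1S)-1-hydroxy-3-(4-hydroxyphenyl)prop-2-yn-1-yl]-6,7-dimethoxy-1,2,3,4-tetrahydronaphthalen-2-ol, via terminal alkyne 10 (not isolated)
Conditions: K2CO3 (3 equiv), MeOH/THF, rt; then 9, PdCl2(PPh3)2 (3 mol%), CuI (5 mol%), 45 °C
Reagents that add atoms: none
Why: Methanolysis of the C(sp)–Si bond frees the terminal alkyne, which undergoes Sonogashira coupling with the aryl iodide; free hydroxyls and the phenol are tolerated and no stereocentre is touched.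

Step 5
Reactants: 11 (1S,2R)-1-[(1S)-1-hydroxy-3-(4-hydroxyphenyl)prop-2-yn-1-yl]-6,7-dimethoxy-1,2,3,4-tetrahydronaphthalen-2-ol
Product: 12 (1S,2R)-1-[(1R,2E)-1-hydroxy-3-(4-hydroxyphenyl)prop-2-en-1-yl]-6,7-dimethoxy-1,2,3,4-tetrahydronaphthalen-2-ol
Conditions: Red-Al (6 equiv), THF, 0 → 45 °C; aq. Rochelle salt
Reagents that add atoms: none
Why: Alkoxide-directed trans-hydroalumination of the propargylic alcohol (Red-Al reduction, H to C-6 and Al to C-7) and protonolysis on work-up give only the (E)-allylic alcohol with the stereocentres unchanged, and the neutral work-up protects the acid-labile p-hydroxycinnamyl alcohol.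

**Compound list**

1 | 4-(3,4-dimethoxyphenyl)butan-2-one | COc1ccc(CCC(C)=O)cc1OC | starting material
2 | 3-(trimethylsilyl)prop-2-ynal | C[Si](C)(C)C#CC=O | starting material
3 | 1-(3,4-dimethoxyphenyl)-5-hydroxy-7-(trimethylsilyl)hept-6-yn-3-one (racemic aldol adduct; lithium alkoxide in the flask, not isolated) | COc1ccc(CCC(=O)CC(O)C#C[Si](C)(C)C)cc1OC | intermediate
4 | 7-(3,4-dimethoxyphenyl)-5-oxo-1-(trimethylsilyl)hept-1-yn-3-yl methanesulfonate (racemic, not isolated) | COc1ccc(CCC(=O)CC(OS(C)(=O)=O)C#C[Si](C)(C)C)cc1OC | intermediate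
5 | (E)-1-(3,4-dimethoxyphenyl)-7-(trimethylsilyl)hept-4-en-6-yn-3-one | COc1ccc(CCC(=O)/C=C/C#C[Si](C)(C)C)cc1OC | intermediate
6 | (3R,4E)-1-(3,4-dimethoxyphenyl)-7-(trimethylsilyl)hept-4-en-6-yn-3-ol | COc1ccc(CC[C@@H](O)/C=C/C#C[Si](C)(C)C)cc1OC | intermediate
7 | (1R)-3-(3,4-dimethoxyphenyl)-1-{(2R,3R)-3-[(trimethylsilyl)ethynyl]oxiran-2-yl}propan-1-ol (erythro, trans-epoxide; heptanoid 3R,4R,5R; not isolated) | COc1ccc(CC[C@@H](O)[C@H]2O[C@@H]2C#C[Si](C)(C)C)cc1OC | intermediate
8 | (1S,2R)-1-[(1S)-1-hydroxy-3-(trimethylsilyl)prop-2-yn-1-yl]-6,7-dimethoxy-1,2,3,4-tetrahydronaphthalen-2-ol | COc1cc2c(cc1OC)[C@H]([C@H](O)C#C[Si](C)(C)C)[C@H](O)CC2 | intermediate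
9 | 4-iodophenol | Oc1ccc(I)cc1 | starting material
10 | (1S,2R)-1-[(1S)-1-hydroxyprop-2-yn-1-yl]-6,7-dimethoxy-1,2,3,4-tetrahydronaphthalen-2-ol (not isolated) | COc1cc2c(cc1OC)[C@H]([C@H](O)C#C)[C@H](O)CC2 | intermediate
11 | (1S,2R)-1-[(1S)-1-hydroxy-3-(4-hydroxyphenyl)prop-2-yn-1-yl]-6,7-dimethoxy-1,2,3,4-tetrahydronaphthalen-2-ol | COc1cc2c(cc1OC)[C@H]([C@H](O)C#Cc1ccc(O)cc1)[C@H](O)CC2 | intermediate
12 | (1S,2R)-1-[(1R,2E)-1-hydroxy-3-(4-hydroxyphenyl)prop-2-en-1-yl]-6,7-dimethoxy-1,2,3,4-tetrahydronaphthalen-2-ol | COc1cc2c(cc1OC)[C@H]([C@H](O)/C=C/c1ccc(O)cc1)[C@H](O)CC2 | target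

**Step count and risks**

Total step count: 5. Longest linear sequence: 5 steps (1 → 5 → 6 → 8 → 11 → 12).

Steps most likely to fail:

Step 3 (highest risk). The ring closure must outrun three competing paths: alcoholysis of the activated epoxide by iPrOH, tBuOH and tartrate left in the flask, a 1,2-hydride shift to a β-hydroxy ketone, and attack at C-5 (7-endo) if titanium stays chelated between the C-3 oxygen and the epoxide. The fallback sets out from 6. The epoxidation is run on its own and the epoxy alcohol 7 is isolated. Its hydroxyl is capped (TESCl, imidazole, DMF) to give the triethylsilyl ether of the epoxy alcohol F1. F1 is cyclised in a clean medium with a non-chelated Lewis acid (SnCl4 or MeAlCl2, CH2Cl2, −78 °C) to the O-triethylsilyl tetralin F2. TBAF (THF, 0 °C) then removes both silyl groups and gives the terminal alkyne 10, where the route is rejoined at the Pd/Cu half of step 4.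

Step 5. The substrate is carried as a trianion, and the phenoxide makes the alkyne electron-rich, so the hydroalumination may stall or need forcing temperatures. The fallback sets out from 10, isolated after the K2CO3/MeOH half of step 4. Pd-catalysed syn-hydrostannation (Bu3SnH, PdCl2(PPh3)2, THF, 0 °C) gives the (E)-alkenylstannane F3. Stille coupling of F3 with 9 (Pd(PPh3)4, CuI, CsF, DMF, 45 °C) gives the target 12 directly, so the alkene geometry comes from a syn addition and no hydride reagent meets the phenol. The route is rejoined at 12.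

Step 1. Deprotonation may not be fully regioselective (some C-3 enolate), and the aldolate can revert or be quenched unproductively when MsCl is added. The fallback sets out from 1. The kinetic enolate is trapped (LDA, TMSCl, THF, −78 °C) as the silyl enol ether F4, which can be freed of its regioisomer by distillation. Mukaiyama aldol addition of F4 to 2 (BF3·OEt2, CH2Cl2, −78 °C) gives the aldol 3, this time isolated. The route is rejoined at 3, which MsCl/Et3N takes through 4 to 5.

**Further compounds**

F1 | step 3 | triethylsilyl ether of 7 at the C-3 hydroxyl (stereocentres as in 7) | COc1ccc(CC[C@@H](O[Si](CC)(CC)CC)[C@H]2O[C@@H]2C#C[Si](C)(C)C)cc1OC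
F2 | step 3 | 2-O-triethylsilyl ether of 8 (stereocentres as in 8) | COc1cc2c(cc1OC)[C@H]([C@H](O)C#C[Si](C)(C)C)[C@H](O[Si](CC)(CC)CC)CC2
F3 | step 5 | 1-[(2E)-1-hydroxy-3-(tributylstannyl)prop-2-en-1-yl]-6,7-dimethoxy-1,2,3,4-tetrahydronaphthalen-2-ol (stereocentres as in 10) | COc1cc2c(cc1OC)[C@H]([C@H](O)/C=C/[Sn](CCCC)(CCCC)CCCC)[C@H](O)CC2
F4 | step 1 | 4-(3,4-dimethoxyphenyl)-2-(trimethylsilyloxy)but-1-ene | COc1ccc(CCC(=C)O[Si](C)(C)C)cc1OC
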